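**Retrosynthetic overview**

1. The butenolide ring (O–C10–C11=C12–C20) is formed last: C20 is CO, inserted by carbonylative lactonisation of a (Z)-12-iodo-11-en-10-ol, and C10(R) comes from asymmetric transfer hydrogenation of a macrocyclic 11-yn-10-one.
2. The 14-membered carbocycle is formed first, by closing C9–C10: a lithiated 2-alkynyl-1,3-dithiane (C10 as masked carbonyl, C11≡C12 already attached) opens an (R)-2-methyl-2-alkenyloxirane (C8–O–C9) at its CH2 carbon.
3. Enabling feature: the tertiary carbinol C8 of the carbocycle and C10, the oxygen-bearing sp3 carbon of the five-membered lactone, stand 1,3 across C9H2. C8(OH)–C9H2 is therefore a ring-opened 2,2-disubstituted epoxide and C10 a latent ketone; oxirane strain drives the closure and unveils C8–OH.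
4. Seco chain: C12–C13 by acetylide alkylation; C1(S) by Heck coupling at C1–C2, Sharpless epoxidation of the resulting dienol and hydroxyl-directed hydride opening.
5. C2–C9 with both methyl groups is (R)-linalool: its carbinol is C4(R), its vinyl group is C3=C2, and its prenyl end becomes C6=C7/C8(S)–OH/C9 by allylic oxidation, Sharpless epoxidation and selenoxide transposition.

Key step: step 14

Assumption: atom numbers C1–C14 and C20 are the cembrane numbers of the target (C1 isopropyl carbinol, C4 and C8 methyl carbinols, C10 lactone carbinol, C20 lactone carbonyl; target = 1S,4R,8S,10R), and commercial (R)-(−)-linalool is taken as enantiomerically pure.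

**Route**

Step 1
Reactants: 1 (R)-(−)-linalool [(3R)-3,7-dimethylocta-1,6-dien-3-ol]
Product: 2 (2E,6R)-2,6-dimethylocta-2,7-diene-1,6-diol
Conditions: SeO2 (0.2 equiv), t-BuOOH (3 equiv), salicylic acid (cat.), CH2Cl2, 0 °C → rt
Reagents that add atoms: tert-butyl hydroperoxide, CC(C)(C)OO
Why: Riley allylic oxidation (ene reaction then [2,3]-sigmatropic shift at selenium, SeO2 turned over by t-BuOOH) should hydroxylate the (E)-methyl group of the trisubstituted alkene, the vinyl carbinol having no allylic C–H; the carbinol stereocentre (C4 of the target) is that of linalool.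

Step 2
Reactants: 2 (2E,6R)-2,6-dimethylocta-2,7-diene-1,6-diol
Product: 3 [(2S,3S)-3-[(3R)-3-hydroxy-3-methylpent-4-en-1-yl]-2-methyloxiran-2-yl]methanol
Conditions: Ti(OiPr)4 (10 mol%), L-(+)-diethyl tartrate (12 mol%), t-BuOOH, 4 Å MS, CH2Cl2, −20 °C
Reagents that add atoms: tert-butyl hydroperoxide, CC(C)(C)OO
Why: Sharpless asymmetric epoxidation: the primary allylic alcohol reacts far faster than the tertiary vinyl carbinol, and L-(+)-diethyl tartrate directs oxygen to the alkene face that gives the (2S,3S)-epoxide, which fixes the future C8 as S.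

Step 3
Reactants: 3 [(2S,3S)-3-[(3R)-3-hydroxy-3-methylpent-4-en-1-yl]-2-methyloxiran-2-yl]methanol
Product: 6 (2R,3E,6R)-2,6-dimethylocta-3,7-diene-1,2,6-triol, via hydroxy selenide 4 (not isolated), via selenoxide 5 (not isolated)
Conditions: (PhSe)2, NaBH4, EtOH, 0 → 60 °C; then 30% H2O2, THF, 0 °C → rt
Reagents that add atoms: none
Why: Epoxide-to-allylic-alcohol transposition through selenide opening and selenoxide syn-elimination: PhSe− should open the trisubstituted epoxide by SN2 attack at the secondary carbon C7 (the other epoxide carbon is quaternary), and the selenoxide can eliminate only toward C6, which gives the (E)-alkene and leaves the C8–O bond and hence the C8 configuration untouched.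

Step 4
Reactants: 6 (2R,3E,6R)-2,6-dimethylocta-3,7-diene-1,2,6-triol
Product: 7 (3R,5E)-3-methyl-6-[(4R)-2,2,4-trimethyl-1,3-dioxolan-4-yl]hexa-1,5-dien-3-ol
Conditions: 2,2-dimethoxypropane, PPTS (cat.), CH2Cl2, rt
Reagents that add atoms: 2,2-dimethoxypropane, COC(C)(C)OC
Why: Acid-catalysed transketalisation should convert only the 1,2-diol into the five-membered acetonide, which stores the C8 and C9 oxygens through the palladium and hydride steps while the isolated tertiary C4–OH stays free.

Step 5
Reactants: 8 4-methylpent-2-yn-1-ol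
Product: 10 (2Z)-3-iodo-4-methylpent-2-en-1-ol, via cyclic alkenylaluminate 9 (not isolated)
Conditions: NaAlH2(OCH2CH2OCH3)2, THF, 0 °C → rt; then I2, −78 → 0 °C
Reagents that add atoms: iodine, II
Why: Hydroxyl-directed trans-hydroalumination of a propargylic alcohol places aluminium on the distal alkyne carbon in a five-membered oxaluminacycle, and iodinolysis with retention should give the (Z)-iodoalkene with iodine cis to CH2OH.

Step 6
Reactants: 7 (3R,5E)-3-methyl-6-[(4R)-2,2,4-trimethyl-1,3-dioxolan-4-yl]hexa-1,5-dien-3-ol; 10 (2Z)-3-iodo-4-methylpent-2-en-1-ol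
Product: 11 (2Z,4E,6R,8E)-6-methyl-3-(propan-2-yl)-9-[(4R)-2,2,4-trimethyl-1,3-dioxolan-4-yl]nona-2,4,8-triene-1,6-diol
Conditions: Pd(OAc)2 (5 mol%), n-Bu4NCl, K2CO3, DMF, 45 °C
Reagents that add atoms: none
Why: Heck reaction: the alkenylpalladium iodide from 10 should add to the unsubstituted vinyl terminus of 7, and because the carbinol carbon has no hydrogen, β-hydride elimination can give only the conjugated (4E)-diene, while the iodoalkene geometry is retained so that the new chain stands cis to CH2OH.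

Step 7
Reactants: 11 (2Z,4E,6R,8E)-6-methyl-3-(propan-2-yl)-9-[(4R)-2,2,4-trimethyl-1,3-dioxolan-4-yl]nona-2,4,8-triene-1,6-diol
Product: 12 [(2R,3S)-3-[(1E,3R,5E)-3-hydroxy-3-methyl-6-[(4R)-2,2,4-trimethyl-1,3-dioxolan-4-yl]hexa-1,5-dien-1-yl]-3-(propan-2-yl)oxiran-2-yl]methanol
Conditions: Ti(OiPr)4 (20 mol%), D-(−)-diethyl tartrate (24 mol%), t-BuOOH, 4 Å MS, CH2Cl2, −25 °C
Reagents that add atoms: tert-butyl hydroperoxide, CC(C)(C)OO
Why: Sharpless asymmetric epoxidation: only the primary allylic alcohol is epoxidised at a useful rate, and D-(−)-diethyl tartrate delivers oxygen to the alkene face that makes the fully substituted epoxide carbon (C1 of the target) S, the catalyst and not the remote C4 and C8 centres controlling the face.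

Step 8
Reactants: 12 [(2R,3S)-3-[(1E,3R,5E)-3-hydroxy-3-methyl-6-[(4R)-2,2,4-trimethyl-1,3-dioxolan-4-yl]hexa-1,5-dien-1-yl]-3-(propan-2-yl)oxiran-2-yl]methanol
Product: 13 (3S,4E,6R,8E)-6-methyl-3-(propan-2-yl)-9-[(4R)-2,2,4-trimethyl-1,3-dioxolan-4-yl]nona-4,8-diene-1,3,6-triol
Conditions: NaAlH2(OCH2CH2OCH3)2, THF, −20 → 0 °C
Reagents that add atoms: none
Why: Hydroxyl-directed hydride opening of a 2,3-epoxy alcohol (the reaction type that gives 1,3-diols): the aluminate bound at the primary oxygen delivers hydride to the adjacent epoxide carbon C14, so the C1–O bond and the C1 configuration are kept and C1 becomes the tertiary carbinol.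

Step 9
Reactants: 13 (3S,4E,6R,8E)-6-methyl-3-(propan-2-yl)-9-[(4R)-2,2,4-trimethyl-1,3-dioxolan-4-yl]nona-4,8-diene-1,3,6-triol
Product: 14 (3S,4E,6R,8E)-1-iodo-6-methyl-3-(propan-2-yl)-9-[(4R)-2,2,4-trimethyl-1,3-dioxolan-4-yl]nona-4,8-diene-3,6-diol
Conditions: I2, PPh3, imidazole, THF, 0 °C
Reagents that add atoms: iodine, II
Why: Appel-type iodination should convert the only primary alcohol, the tertiary allylic carbinols being too hindered to be substituted under the imidazole-buffered conditions.

Step 10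
Reactants: 15 3,3-diethoxyprop-1-yne; 16 propane-1,3-dithiol
Product: 17 2-ethynyl-1,3-dithiane
Conditions: BF3·OEt2 (cat.), CH2Cl2, 0 °C → rt
Reagents that add atoms: none
Why: Lewis-acid-catalysed transthioacetalisation of the diethyl acetal, driven by formation of the six-membered dithioacetal.

Step 11
Reactants: 14 (3S,4E,6R,8E)-1-iodo-6-methyl-3-(propan-2-yl)-9-[(4R)-2,2,4-trimethyl-1,3-dioxolan-4-yl]nona-4,8-diene-3,6-diol; 17 2-ethynyl-1,3-dithiane
Product: 19 (5S,6E,8R,10E)-1-(1,3-dithian-2-yl)-8-methyl-5-(propan-2-yl)-11-[(4R)-2,2,4-trimethyl-1,3-dioxolan-4-yl]undeca-6,10-dien-1-yne-5,8-diol, via lithium acetylide 18 (not isolated)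
Conditions: 17 (3.5 equiv), n-BuLi (3.4 equiv), THF, −78 °C; then 14, DMPU, −78 °C → rt
Reagents that add atoms: none
Why: SN2 alkylation of a lithium acetylide by a primary iodide in a dipolar cosolvent: the acetylenic C–H of 17 is far more acidic than its dithiane C–H so only the acetylide forms, and the excess acetylide covers the two tertiary hydroxyls of 14 as lithium alkoxides.

Step 12
Reactants: 19 (5S,6E,8R,10E)-1-(1,3-dithian-2-yl)-8-methyl-5-(propan-2-yl)-11-[(4R)-2,2,4-trimethyl-1,3-dioxolan-4-yl]undeca-6,10-dien-1-yne-5,8-diol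
Product: 20 (2R,3E,6R,7E,9S)-13-(1,3-dithian-2-yl)-2,6-dimethyl-9-(propan-2-yl)trideca-3,7-dien-12-yne-1,2,6,9-tetrol
Conditions: PPTS (0.2 equiv), MeOH, rt
Reagents that add atoms: none
Why: Acid-catalysed transketalisation to methanol removes the terminal acetonide under conditions mild enough for the dithiane and the tertiary allylic carbinols.

Step 13
Reactants: 20 (2R,3E,6R,7E,9S)-13-(1,3-dithian-2-yl)-2,6-dimethyl-9-(propan-2-yl)trideca-3,7-dien-12-yne-1,2,6,9-tetrol
Product: 22 (5S,6E,8R,10E)-1-(1,3-dithian-2-yl)-8-methyl-11-[(2R)-2-methyloxiran-2-yl]-5-(propan-2-yl)undeca-6,10-dien-1-yne-5,8-diol, via primary tosylate 21 (not isolated)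
Conditions: TsCl, Et3N, Bu2SnO (5 mol%), CH2Cl2, 0 °C → rt; then K2CO3, MeOH, 0 °C → rt
Reagents that add atoms: none
Why: Tin-acetal-catalysed sulfonylation is selective for the primary hydroxyl of the 1,2-diol, and the neighbouring tertiary alkoxide then displaces tosylate in an intramolecular Williamson etherification (3-exo-tet), so the C8–O bond is retained and the epoxide carries the C8 configuration set in step 2 (the descriptor R results only from changed priorities).

Step 14
Reactants: 22 (5S,6E,8R,10E)-1-(1,3-dithian-2-yl)-8-methyl-11-[(2R)-2-methyloxiran-2-yl]-5-(propan-2-yl)undeca-6,10-dien-1-yne-5,8-diol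
Product: 24 (1S,2E,4R,6E,8S)-4,8-dimethyl-1-(propan-2-yl)-10,10-[propane-1,3-diylbis(sulfanediyl)]cyclotetradeca-2,6-dien-11-yne-1,4,8-triol, via trilithiated dithiane 23 (not isolated)
Conditions: n-BuLi (3.3 equiv), THF, −78 → −40 °C; then cannulation into THF–DMPU (10:1, final 0.002 M), −20 °C → rt; aq. NH4Cl
Reagents that add atoms: none
Why: n-BuLi first turns the two tertiary hydroxyls into lithium alkoxides and then removes the C10–H of the dithiane, which is acidified by two sulfur atoms and the alkyne; the 2-lithio-2-alkynyl-1,3-dithiane attacks the CH2 carbon C9 of the oxirane in an SN2 step anti to the C9–O bond, and release of the oxirane strain makes the C9–C10 bond formation irreversible while the oxygen stays on C8 as the alkoxide. The closest known reaction types are the Corey–Seebach opening of 2,2-disubstituted epoxides by 2-lithio-1,3-dithianes and the closure of 14-membered cembrane rings by intramolecular alkylation of sulfur- or nitrile-stabilised carbanions with epoxides or allylic halides. The 14-membered carbocycle closes in the 14-exo-tet mode under pseudo-high dilution; no second ring is formed. No new stereocentre arises: C8 keeps the configuration fixed by the Sharpless epoxidation of step 2 because only its CH2 neighbour is attacked, and C10 remains an achiral dithioketal carbon until step 16. The step needs attack at C9 instead of tertiary C8 or conjugate (SN2′) attack at C6, and bond formation at the dithiane carbon instead of the alkyne terminus C12: the primary versus tertiary carbon secures the first, the strained 11-membered ring and the internal position of C6 disfavour the second, and attack through C12 would demand a 12-membered tetrasubstituted allene. The alkoxides on C1 and C4 cannot intercept the epoxide because the (E)-double bonds C2=C3 and C6=C7 keep them from reaching C9 through a ring of workable size.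

Step 15
Reactants: 24 (1S,2E,4R,6E,8S)-4,8-dimethyl-1-(propan-2-yl)-10,10-[propane-1,3-diylbis(sulfanediyl)]cyclotetradeca-2,6-dien-11-yne-1,4,8-triol
Product: 25 (6S,7E,9R,11E,13S)-6,9,13-trihydroxy-9,13-dimethyl-6-(propan-2-yl)cyclotetradeca-7,11-dien-2-yn-1-one
Conditions: MeI, CaCO3, MeCN–H2O (4:1), 40 °C
Reagents that add atoms: water, O
Why: Alkylative dithiane hydrolysis: S-methylation turns the dithioketal into a leaving group and water delivers the carbonyl oxygen under CaCO3-buffered, nearly neutral conditions that should spare the β-hydroxy ynone from retro-aldol cleavage and the tertiary allylic alcohols from ionisation.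

Step 16
Reactants: 25 (6S,7E,9R,11E,13S)-6,9,13-trihydroxy-9,13-dimethyl-6-(propan-2-yl)cyclotetradeca-7,11-dien-2-yn-1-one
Product: 26 (1S,2E,4R,6E,8S,10R)-4,8-dimethyl-1-(propan-2-yl)cyclotetradeca-2,6-dien-11-yne-1,4,8,10-tetrol
Conditions: Ru[(R,R)-TsDPEN](p-cymene) (5 mol%), i-PrOH, rt
Reagents that add atoms: none
Why: Noyori asymmetric transfer hydrogenation of an ynone by the base-free amido ruthenium complex: the catalyst differentiates the alkynyl from the CH2 substituent, and the (R,R)-ligand should deliver hydride to the face that gives the (10R)-propargylic alcohol, the reagent overriding the C8 carbinol.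

Step 17
Reactants: 26 (1S,2E,4R,6E,8S,10R)-4,8-dimethyl-1-(propan-2-yl)cyclotetradeca-2,6-dien-11-yne-1,4,8,10-tetrol
Product: 28 (1S,2E,4R,6E,8S,10R,11Z)-12-iodo-4,8-dimethyl-1-(propan-2-yl)cyclotetradeca-2,6,11-triene-1,4,8,10-tetrol, via alkenylaluminate 27 (not isolated)
Conditions: NaAlH2(OCH2CH2OCH3)2 (6 equiv), THF, 0 °C → rt; then I2, −78 °C
Reagents that add atoms: iodine, II
Why: Hydroxyl-directed trans-hydroalumination of the propargylic alcohol places aluminium on C12 in a five-membered oxaluminacycle and hydrogen on C11, and iodinolysis with retention gives the (Z)-iodoalkene whose iodine is cis to the C10 carbinol, the geometry needed for lactonisation.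

Step 18
Reactants: 28 (1S,2E,4R,6E,8S,10R,11Z)-12-iodo-4,8-dimethyl-1-(propan-2-yl)cyclotetradeca-2,6,11-triene-1,4,8,10-tetrol
Product: 29 (1S,2E,4R,6E,8S,10R,11Z)-1,4,8-trihydroxycembra-2,6,11-trien-20,10-olide (CHEBI:68873)
Conditions: PdCl2(PPh3)2 (5 mol%), CO (1 atm), Et3N, THF, 50 °C
Reagents that add atoms: carbon monoxide, [C-]#[O+]
Why: Carbonylative lactonisation: oxidative addition of zerovalent palladium to the alkenyl iodide, CO insertion and capture of the acylpalladium by the cis C10 hydroxyl close the butenolide without touching the C10–O bond, so all four stereocentres are kept.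

**Compound list**

1 | (R)-(−)-linalool, (3R)-3,7-dimethylocta-1,6-dien-3-ol | C=C[C@](C)(O)CCC=C(C)C | starting material
2 | (2E,6R)-2,6-dimethylocta-2,7-diene-1,6-diol | C=C[C@](C)(O)CC/C=C(\C)CO | intermediate
3 | [(2S,3S)-3-[(3R)-3-hydroxy-3-methylpent-4-en-1-yl]-2-methyloxiran-2-yl]methanol | C=C[C@](C)(O)CC[C@@H]1O[C@@]1(C)CO | intermediate
4 | (2S,3R,6R)-2,6-dimethyl-3-(phenylselanyl)oct-7-ene-1,2,6-triol | C=C[C@](C)(O)CC[C@@H]([Se]c1ccccc1)[C@@](C)(O)CO | intermediate
5 | (2S,3R,6R)-2,6-dimethyl-3-(phenylseleninyl)oct-7-ene-1,2,6-triol | C=C[C@](C)(O)CC[C@@H]([Se](=O)c1ccccc1)[C@@](C)(O)CO | intermediate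
6 | (2R,3E,6R)-2,6-dimethylocta-3,7-diene-1,2,6-triol | C=C[C@](C)(O)C/C=C/[C@@](C)(O)CO | intermediate
7 | (3R,5E)-3-methyl-6-[(4R)-2,2,4-trimethyl-1,3-dioxolan-4-yl]hexa-1,5-dien-3-ol | C=C[C@](C)(O)C/C=C/[C@@](C)(O1)COC1(C)C | intermediate
8 | 4-methylpent-2-yn-1-ol | CC(C)C#CCO | starting material
9 | sodium 2,2-bis(2-methoxyethoxy)-3-(propan-2-yl)-2,5-dihydro-1,2-oxaluminol-2-uide | [Na+].CC(C)C1=CCO[Al-]1(OCCOC)OCCOC | intermediate
10 | (2Z)-3-iodo-4-methylpent-2-en-1-ol | OC/C=C(\I)C(C)C | intermediate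
11 | (2Z,4E,6R,8E)-6-methyl-3-(propan-2-yl)-9-[(4R)-2,2,4-trimethyl-1,3-dioxolan-4-yl]nona-2,4,8-triene-1,6-diol | OC/C=C(\C=C\[C@](C)(O)C/C=C/[C@@](C)(O1)COC1(C)C)C(C)C | intermediate
12 | [(2R,3S)-3-[(1E,3R,5E)-3-hydroxy-3-methyl-6-[(4R)-2,2,4-trimethyl-1,3-dioxolan-4-yl]hexa-1,5-dien-1-yl]-3-(propan-2-yl)oxiran-2-yl]methanol | OC[C@H]1O[C@]1(/C=C/[C@](C)(O)C/C=C/[C@@](C)(O2)COC2(C)C)C(C)C | intermediate
13 | (3S,4E,6R,8E)-6-methyl-3-(propan-2-yl)-9-[(4R)-2,2,4-trimethyl-1,3-dioxolan-4-yl]nona-4,8-diene-1,3,6-triol | OCC[C@@](O)(/C=C/[C@](C)(O)C/C=C/[C@@](C)(O1)COC1(C)C)C(C)C | intermediate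
14 | (3S,4E,6R,8E)-1-iodo-6-methyl-3-(propan-2-yl)-9-[(4R)-2,2,4-trimethyl-1,3-dioxolan-4-yl]nona-4,8-diene-3,6-diol | ICC[C@@](O)(/C=C/[C@](C)(O)C/C=C/[C@@](C)(O1)COC1(C)C)C(C)C | intermediate
15 | 3,3-diethoxyprop-1-yne | C#CC(OCC)OCC | starting material
16 | propane-1,3-dithiol | SCCCS | starting material
17 | 2-ethynyl-1,3-dithiane | C#CC1SCCCS1 | intermediate
18 | lithium 2-(1,3-dithian-2-yl)ethyn-1-ide | [Li+].[C-]#CC1SCCCS1 | intermediate
19 | (5S,6E,8R,10E)-1-(1,3-dithian-2-yl)-8-methyl-5-(propan-2-yl)-11-[(4R)-2,2,4-trimethyl-1,3-dioxolan-4-yl]undeca-6,10-dien-1-yne-5,8-diol | C1(C#CCC[C@@](O)(/C=C/[C@](C)(O)C/C=C/[C@@](C)(O2)COC2(C)C)C(C)C)SCCCS1 | intermediate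
20 | (2R,3E,6R,7E,9S)-13-(1,3-dithian-2-yl)-2,6-dimethyl-9-(propan-2-yl)trideca-3,7-dien-12-yne-1,2,6,9-tetrol | C1(C#CCC[C@@](O)(/C=C/[C@](C)(O)C/C=C/[C@@](C)(O)CO)C(C)C)SCCCS1 | intermediate
21 | 1-O-(4-methylbenzenesulfonyl) derivative of 20 (primary tosylate) | C1(C#CCC[C@@](O)(/C=C/[C@](C)(O)C/C=C/[C@@](C)(O)COS(=O)(=O)c2ccc(C)cc2)C(C)C)SCCCS1 | intermediate
22 | (5S,6E,8R,10E)-1-(1,3-dithian-2-yl)-8-methyl-11-[(2R)-2-methyloxiran-2-yl]-5-(propan-2-yl)undeca-6,10-dien-1-yne-5,8-diol | C1(C#CCC[C@@](O)(/C=C/[C@](C)(O)C/C=C/[C@@]2(C)OC2)C(C)C)SCCCS1 | intermediate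
23 | trilithium salt of 22 (dithiane C2 carbanion, both tertiary alkoxides) | [Li+].[Li+].[Li+].[C-]1(C#CCC[C@@]([O-])(/C=C/[C@](C)([O-])C/C=C/[C@@]2(C)OC2)C(C)C)SCCCS1 | intermediate
24 | (1S,2E,4R,6E,8S)-4,8-dimethyl-1-(propan-2-yl)-10,10-[propane-1,3-diylbis(sulfanediyl)]cyclotetradeca-2,6-dien-11-yne-1,4,8-triol | CC(C)[C@]1(O)/C=C/[C@](C)(O)C/C=C/[C@@](C)(O)CC2(SCCCS2)C#CCC1 | intermediate
25 | (6S,7E,9R,11E,13S)-6,9,13-trihydroxy-9,13-dimethyl-6-(propan-2-yl)cyclotetradeca-7,11-dien-2-yn-1-one | CC(C)[C@]1(O)/C=C/[C@](C)(O)C/C=C/[C@@](C)(O)CC(=O)C#CCC1 | intermediate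
26 | (1S,2E,4R,6E,8S,10R)-4,8-dimethyl-1-(propan-2-yl)cyclotetradeca-2,6-dien-11-yne-1,4,8,10-tetrol | CC(C)[C@]1(O)/C=C/[C@](C)(O)C/C=C/[C@@](C)(O)C[C@@H](O)C#CCC1 | intermediate
27 | tetrasodium alkenylaluminate of 26 (C10–O–Al–C12 oxaluminole, the three tertiary oxygens as hydrido-alkoxyaluminates) | [Na+].[Na+].[Na+].[Na+].CC(C)[C@]1(O[AlH-](OCCOC)OCCOC)/C=C/[C@](C)(O[AlH-](OCCOC)OCCOC)C/C=C/[C@@](C)(O[AlH-](OCCOC)OCCOC)C[C@H]2O[Al-](OCCOC)(OCCOC)C(CC1)=C2 | intermediate
28 | (1S,2E,4R,6E,8S,10R,11Z)-12-iodo-4,8-dimethyl-1-(propan-2-yl)cyclotetradeca-2,6,11-triene-1,4,8,10-tetrol | CC(C)[C@]1(O)/C=C/[C@](C)(O)C/C=C/[C@@](C)(O)C[C@@H](O)/C=C(\I)CC1 | intermediate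
29 | (1S,2E,4R,6E,8S,10R,11Z)-1,4,8-trihydroxycembra-2,6,11-trien-20,10-olide (CHEBI:68873) | CC(C)[C@]1(O)/C=C/[C@](C)(O)C/C=C/[C@@](C)(O)C[C@@H]2C=C(CC1)C(=O)O2 | target

**Step count**

Total step count: 18.
Longest linear sequence: 16 steps (from 1 to 29 through steps 1–4, 6–9 and 11–18; steps 5 and 10 are side branches).

**Steps most likely to fail, with fallbacks**

1. Step 14 (ring closure). The trilithiated species may aggregate, so that intermolecular epoxide opening (oligomerisation) or misdirected attack (SN2′ at C6, or through the alkyne terminus) competes with the 14-exo-tet closure. The fallback sets out from 22 and changes the reacting species from a trianion to a monoanion. Both tertiary hydroxyls would be capped with N-(trimethylsilyl)imidazole to give the bis(trimethylsilyl) ether F1. One equivalent of n-BuLi in THF–HMPA would then form only the dithiane carbanion, whose epoxide opening under high dilution should give the macrocyclic bis(trimethylsilyl) ether F2. K2CO3 in MeOH removes both silyl groups and the route is rejoined at 24.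

2. Step 7 (epoxidation of the dienol). The titanium alkoxide may ionise and open the tertiary, allylic epoxide as it forms, with loss of material and of face selectivity. The fallback sets out from 11 and replaces the titanium–tartrate system by a ketone-catalysed dioxirane epoxidation in basic buffer. The primary hydroxyl would be silylated (TBSCl, imidazole) to the silyl ether F3. Shi epoxidation would then give the silyl-protected epoxide F4, using the D-fructose-derived ketone, KHSO5, K2CO3 and n-Bu4NHSO4 in MeCN–dimethoxymethane–buffer at pH about 10.5 and 0 °C. In the spiro transition state this ketone should attack the same face of the trisubstituted alkene as D-(−)-tartrate. TBAF removes the silyl group and the route is rejoined at 12.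

3. Step 17 (hydroalumination–iodination). Hydride delivery within the tetra-alkoxide aggregate may be incomplete or misdirected, and the large excess of aluminium hydride complicates the iodine quench. The fallback sets out from 26 and uses catalytic trans-hydrosilylation in place of stoichiometric aluminate. Benzyldimethylsilane with [Cp*Ru(MeCN)3]PF6 (cat.) in CH2Cl2 at 0 °C should add trans across the propargylic alkyne with silicon on the carbon distal to the hydroxyl, giving the (Z)-alkenylsilane F5. Iododesilylation with N-iodosuccinimide in hexafluoroisopropanol at 0 °C proceeds with retention and the route is rejoined at 28.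

Further compounds
F1 | step 14 | bis(trimethylsilyl) ether (both tertiary oxygens) of 22 | C1(C#CCC[C@@](O[Si](C)(C)C)(/C=C/[C@](C)(O[Si](C)(C)C)C/C=C/[C@@]2(C)OC2)C(C)C)SCCCS1
F2 | step 14 | 1,4-bis-O-(trimethylsilyl) ether of 24 (C8 hydroxyl free) | CC(C)[C@]1(O[Si](C)(C)C)/C=C/[C@](C)(O[Si](C)(C)C)C/C=C/[C@@](C)(O)CC2(SCCCS2)C#CCC1
F3 | step 7 | 1-O-(tert-butyldimethylsilyl) ether of 11 | CC(C)(C)[Si](C)(C)OC/C=C(\C=C\[C@](C)(O)C/C=C/[C@@](C)(O1)COC1(C)C)C(C)C
F4 | step 7 | O-(tert-butyldimethylsilyl) ether of 12 | CC(C)(C)[Si](C)(C)OC[C@H]1O[C@]1(/C=C/[C@](C)(O)C/C=C/[C@@](C)(O2)COC2(C)C)C(C)C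
F5 | step 17 | (1S,2E,4R,6E,8S,10R,11Z)-12-[benzyl(dimethyl)silyl]-4,8-dimethyl-1-(propan-2-yl)cyclotetradeca-2,6,11-triene-1,4,8,10-tetrol | CC(C)[C@]1(O)/C=C/[C@](C)(O)C/C=C/[C@@](C)(O)C[C@@H](O)/C=C(\[Si](C)(C)Cc2ccccc2)CC1
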